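**Strategy**

Numbering: aromatic ring A = C4a, C5 and C6 (phenols), C7 (acid), C8, C8a; saturated ring B = C1 (side-chain carbon), C2, C3, C4 (methyl carbon); side chain C11(C20H2O)–C12–C16. The route rests on closing ring B at the C8a–C1 bond by a stereospecific Friedel–Crafts opening of a cis-2,3-dialkyloxetane. It exploits two features: C8a is para to the C6 oxygen, and C8a and the C20 oxygen stand 1,3 across C1–C11. In one operation the arene displaces the oxetane oxygen at C1 with inversion, turns an Evans syn-aldol pair into the C1/C11 dyad and frees the C20 hydroxyl. The precursor is an acyclic oxetane on a catechol acetonide, with C4 and C15 already set.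

Key step: step 10

Note: in step 2 whichever ligand antipode gives the R aldehyde from the E alkenol is used, and nothing else depends on which one that is.
Remark: locants C1–C20 in the text follow the overview; systematic names carry their own numbering; TBDPS = tert-butyldiphenylsilyl.

**Route**

Step 1
Reactants: 1 2,2-dimethyl-1,3-benzodioxole
Product: 3 (2,2-dimethyl-1,3-benzodioxol-4-yl)boronic acid, via aryllithium 2 (not isolated)
Conditions: n-BuLi, THF, 0 °C; B(OiPr)3, −78 °C to rt; 1 M HCl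
Reagents that add atoms: triisopropyl borate CC(C)OB(OC(C)C)OC(C)C; water O
Why: Directed ortho-metalation places lithium next to a ring oxygen (the two ortho positions are equivalent), and borate quench with hydrolysis should give the boronic acid.

Step 2
Reactants: 3 (2,2-dimethyl-1,3-benzodioxol-4-yl)boronic acid; 4 (E)-pent-3-en-1-ol
Product: 5 (R)-4-(2,2-dimethyl-1,3-benzodioxol-4-yl)pentanal
Conditions: Pd(MeCN)2(OTs)2 (6 mol %), Cu(OTf)2 (6 mol %), 2-(4-tert-butyl-4,5-dihydrooxazol-2-yl)-5-(trifluoromethyl)pyridine (13 mol %; the antipode that gives (R)-5), 3 Å molecular sieves, O2 (1 atm), DMF, rt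
Reagents that add atoms: none
Why: In this enantioselective redox-relay oxidative Heck arylation the aryl group adds to the alkene carbon remote from the hydroxyl, palladium walks to the carbinol carbon by β-hydride elimination and reinsertion and leaves as the aldehyde, and the chiral pyridine–oxazoline ligand selects the alkene face so that C4 should form as R.

Step 3
Reactants: 6 (S)-3-bromo-2-methylpropan-1-ol
Product: 7 (S)-(3-bromo-2-methylpropoxy)(tert-butyl)diphenylsilane
Conditions: TBDPSCl, imidazole, DMF, rt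
Reagents that add atoms: tert-butyl(chloro)diphenylsilane CC(C)(C)[Si](Cl)(c1ccccc1)c1ccccc1
Why: Standard silylation of a primary alcohol that does not involve the stereocentre.

Step 4
Reactants: 7 (S)-(3-bromo-2-methylpropoxy)(tert-butyl)diphenylsilane; 8 ethyl 4-bromobutanoate
Product: 10 ethyl (R)-7-[(tert-butyldiphenylsilyl)oxy]-6-methylheptanoate, via Grignard reagent 9 (not isolated)
Conditions: Mg, THF, 40 °C; then added slowly to 8, Li2CuCl4 (3 mol %), NMP, THF, 0 °C to rt
Reagents that add atoms: none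
Why: Grignard formation and copper-catalysed sp3–sp3 cross-coupling with a primary bromide tolerate the ester in the presence of NMP, and the stereocentre (C15) lies β to the reacting carbon and is untouched, its descriptor changing from S to R only through the priority rules.

Step 5
Reactants: 10 ethyl (R)-7-[(tert-butyldiphenylsilyl)oxy]-6-methylheptanoate
Product: 11 (R)-7-[(tert-butyldiphenylsilyl)oxy]-6-methylheptanoic acid
Conditions: LiOH, THF/MeOH/H2O, rt; 1 M HCl to pH 3
Reagents that add atoms: lithium hydroxide [Li+].[OH-]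
Why: Saponification of the ethyl ester, to which the primary silyl ether is stable at room temperature.

Step 6
Reactants: 11 (R)-7-[(tert-butyldiphenylsilyl)oxy]-6-methylheptanoic acid; 12 (S)-4-benzyloxazolidin-2-one
Product: 14 (S)-4-benzyl-3-{(R)-7-[(tert-butyldiphenylsilyl)oxy]-6-methylheptanoyl}oxazolidin-2-one, via mixed pivalic anhydride 13 (not isolated)
Conditions: PivCl, Et3N, THF, −20 °C; then 12, LiCl, −20 °C to rt
Reagents that add atoms: none
Why: N-Acylation of the oxazolidinone through the mixed pivalic anhydride, promoted by LiCl and Et3N, touches no stereocentre.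

Step 7
Reactants: 14 (S)-4-benzyl-3-{(R)-7-[(tert-butyldiphenylsilyl)oxy]-6-methylheptanoyl}oxazolidin-2-one; 5 (R)-4-(2,2-dimethyl-1,3-benzodioxol-4-yl)pentanal
Product: 16 (S)-4-benzyl-3-[(2S,3R,6R)-2-{(R)-5-[(tert-butyldiphenylsilyl)oxy]-4-methylpentyl}-6-(2,2-dimethyl-1,3-benzodioxol-4-yl)-3-hydroxyheptanoyl]oxazolidin-2-one, via Z boron enolate 15 (not isolated)
Conditions: Bu2BOTf, iPr2NEt, CH2Cl2, 0 °C; 5, −78 to 0 °C; pH 7 buffer, MeOH, H2O2, 0 °C
Reagents that add atoms: none
Why: In this Evans syn aldol reaction the Z boron enolate reacts through a closed chair transition state on the enolate face away from the auxiliary benzyl group, which should set C11 as S and the C1 carbinol as R (2,3-syn) irrespective of the remote C4 and C15 centres.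

Step 8
Reactants: 16 syn-aldol adduct
Product: 17 (2R,3R,6R)-2-{(R)-5-[(tert-butyldiphenylsilyl)oxy]-4-methylpentyl}-6-(2,2-dimethyl-1,3-benzodioxol-4-yl)heptane-1,3-diol
Conditions: LiBH4, H2O (1 equiv), Et2O, 0 °C
Reagents that add atoms: none
Why: Reductive cleavage of the N-acyloxazolidinone gives the primary alcohol and returns the auxiliary without touching the stereocentres (the C11 descriptor becomes R only because C20 loses priority).

Step 9
Reactants: 17 syn-1,3-diol
Product: 19 tert-butyl{[(R)-5-{(2R,3R)-2-[(R)-3-(2,2-dimethyl-1,3-benzodioxol-4-yl)butyl]oxetan-3-yl}-2-methylpentyl]oxy}diphenylsilane (cis-oxetane), via primary tosylate 18 (not isolated)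
Conditions: TsCl, Et3N, cat. DMAP, CH2Cl2, 0 °C; then KOtBu, THF, 0 °C to rt
Reagents that add atoms: none
Why: Selective sulfonylation of the primary hydroxyl and intramolecular Williamson etherification (4-exo-tet) by the C1 alkoxide break no bond to a stereocentre, so the syn diol should give the cis-2,3-dialkyloxetane.

Step 10
Reactants: 19 cis-oxetane
Product: 20 (2S,6R)-7-[(tert-butyldiphenylsilyl)oxy]-2-[(1S,4R)-5,6-(isopropylidenedioxy)-4-methyl-1,2,3,4-tetrahydronaphthalen-1-yl]-6-methylheptan-1-ol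
Conditions: BF3·OEt2 (20 mol %), CH2Cl2 (high dilution), −78 to −20 °C; aq. NaHCO3
Reagents that add atoms: none
Why: BF3 coordinates the oxetane oxygen and C8a of ring A, para to the C6 oxygen and ortho to the tether, attacks C1 from the side opposite the C1–O bond; the Wheland intermediate then passes its proton to the boron alkoxide, which restores the aromatic ring and the Lewis acid. The closest known reaction type is the Friedel–Crafts alkylation of arenes by Lewis-acid opening of oxetanes, the four-membered counterpart of the epoxy–arene cyclization. Ring B closes in a 6-exo-tet mode, the breaking C1–O bond lying outside the new ring; attack at C20 would need an eight-membered ring and the other ortho carbon (C5) carries oxygen, so only C8a can react. C1 is the only new stereocentre and is set by inversion of the R carbinol carbon to S, while C11, C4 and C15 are carried through, which should give the 1,4-trans tetralin with the S,S dyad at C1/C11. The step needs substitution to outrun ionisation of the secondary C1–O bond (hydride shift, loss of fidelity), which is secured by ring strain, low temperature, a non-ionising solvent and an electron-rich arene: the planar acetonide holds the C6 oxygen lone pair in conjugation and the carboxyl group is not yet present.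

Step 11
Reactants: 20 tetralin alcohol
Product: 22 (5R,8S)-8-{(2S,6R)-7-[(tert-butyldiphenylsilyl)oxy]-1-hydroxy-6-methylheptan-2-yl}-3,4-(isopropylidenedioxy)-5-methyl-5,6,7,8-tetrahydronaphthalene-2-carboxylic acid, via dilithio species 21 (not isolated)
Conditions: s-BuLi (2.5 equiv), TMEDA, THF, −78 to −30 °C; CO2, −78 °C to rt; 1 M HCl to pH 3, 0 °C
Reagents that add atoms: carbon dioxide O=C=O
Why: In this directed ortho-metalation the hydroxyl is deprotonated first, the second equivalent of s-BuLi lithiates C7, the only ring position ortho to a dioxole oxygen, and CO2 traps the aryllithium as the carboxylic acid.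

Step 12
Reactants: 22 hydroxy acid
Product: 24 (5R,8S)-8-[(2S,6R)-1,7-diacetoxy-6-methylheptan-2-yl]-3,4-(isopropylidenedioxy)-5-methyl-5,6,7,8-tetrahydronaphthalene-2-carboxylic acid, via diol acid 23 (not isolated)
Conditions: TBAF, THF, rt; then Ac2O, pyridine, cat. DMAP, 0 °C to rt; aqueous work-up
Reagents that add atoms: acetic anhydride CC(=O)OC(C)=O
Why: Fluoride cleaves the silyl ether and both primary alcohols are then acetylated in the same flask, any mixed anhydride at the aryl carboxyl being hydrolysed during aqueous work-up.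

Step 13
Reactants: 24 diacetate acetonide
Product: 25 (5R,8S)-8-[(2S,6R)-1,7-diacetoxy-6-methylheptan-2-yl]-3,4-dihydroxy-5-methyl-5,6,7,8-tetrahydronaphthalene-2-carboxylic acid (CNP0245723.1)
Conditions: TFA/H2O (9:1), 0 °C to rt
Reagents that add atoms: none
Why: Acid hydrolysis of the catechol isopropylidene ketal should release the two phenols while the primary acetates and the carboxylic acid are stable to aqueous TFA at room temperature.

**Compound list**

1 | 2,2-dimethyl-1,3-benzodioxole | CC1(C)Oc2ccccc2O1 | starting material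
2 | (2,2-dimethyl-1,3-benzodioxol-4-yl)lithium | [Li]c1cccc2OC(C)(C)Oc12 | intermediate
3 | (2,2-dimethyl-1,3-benzodioxol-4-yl)boronic acid | OB(O)c1cccc2OC(C)(C)Oc12 | intermediate
4 | (E)-pent-3-en-1-ol | C/C=C/CCO | starting material
5 | (R)-4-(2,2-dimethyl-1,3-benzodioxol-4-yl)pentanal | C[C@H](CCC=O)c1cccc2OC(C)(C)Oc12 | intermediate
6 | (S)-3-bromo-2-methylpropan-1-ol | OC[C@H](C)CBr | starting material
7 | (S)-(3-bromo-2-methylpropoxy)(tert-butyl)diphenylsilane | CC(C)(C)[Si](c1ccccc1)(c1ccccc1)OC[C@H](C)CBr | intermediate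
8 | ethyl 4-bromobutanoate | CCOC(=O)CCCBr | starting material
9 | (S)-{3-[(tert-butyldiphenylsilyl)oxy]-2-methylpropyl}magnesium bromide | CC(C)(C)[Si](c1ccccc1)(c1ccccc1)OC[C@H](C)C[Mg]Br | intermediate
10 | ethyl (R)-7-[(tert-butyldiphenylsilyl)oxy]-6-methylheptanoate | CC(C)(C)[Si](c1ccccc1)(c1ccccc1)OC[C@H](C)CCCCC(=O)OCC | intermediate
11 | (R)-7-[(tert-butyldiphenylsilyl)oxy]-6-methylheptanoic acid | CC(C)(C)[Si](c1ccccc1)(c1ccccc1)OC[C@H](C)CCCCC(=O)O | intermediate
12 | (S)-4-benzyloxazolidin-2-one | O=C1N[C@@H](Cc2ccccc2)CO1 | starting material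
13 | (R)-7-[(tert-butyldiphenylsilyl)oxy]-6-methylheptanoic pivalic anhydride | CC(C)(C)[Si](c1ccccc1)(c1ccccc1)OC[C@H](C)CCCCC(=O)OC(=O)C(C)(C)C | intermediate
14 | (S)-4-benzyl-3-{(R)-7-[(tert-butyldiphenylsilyl)oxy]-6-methylheptanoyl}oxazolidin-2-one | CC(C)(C)[Si](c1ccccc1)(c1ccccc1)OC[C@H](C)CCCCC(=O)N1[C@@H](Cc2ccccc2)COC1=O | intermediate
15 | (S)-4-benzyl-3-{(R,Z)-1-[(dibutylboranyl)oxy]-7-[(tert-butyldiphenylsilyl)oxy]-6-methylhept-1-en-1-yl}oxazolidin-2-one | CCCCB(CCCC)O/C(=C\CCC[C@@H](C)CO[Si](c1ccccc1)(c1ccccc1)C(C)(C)C)N1[C@@H](Cc2ccccc2)COC1=O | intermediate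
16 | (S)-4-benzyl-3-[(2S,3R,6R)-2-{(R)-5-[(tert-butyldiphenylsilyl)oxy]-4-methylpentyl}-6-(2,2-dimethyl-1,3-benzodioxol-4-yl)-3-hydroxyheptanoyl]oxazolidin-2-one | C[C@H](CC[C@@H](O)[C@H](CCC[C@@H](C)CO[Si](c1ccccc1)(c1ccccc1)C(C)(C)C)C(=O)N1[C@@H](Cc2ccccc2)COC1=O)c1cccc2OC(C)(C)Oc12 | intermediate
17 | (2R,3R,6R)-2-{(R)-5-[(tert-butyldiphenylsilyl)oxy]-4-methylpentyl}-6-(2,2-dimethyl-1,3-benzodioxol-4-yl)heptane-1,3-diol | C[C@H](CC[C@@H](O)[C@H](CCC[C@@H](C)CO[Si](c1ccccc1)(c1ccccc1)C(C)(C)C)CO)c1cccc2OC(C)(C)Oc12 | intermediate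
18 | (2R,3R,6R)-2-{(R)-5-[(tert-butyldiphenylsilyl)oxy]-4-methylpentyl}-6-(2,2-dimethyl-1,3-benzodioxol-4-yl)-3-hydroxyheptyl 4-methylbenzenesulfonate | C[C@H](CC[C@@H](O)[C@H](CCC[C@@H](C)CO[Si](c1ccccc1)(c1ccccc1)C(C)(C)C)COS(=O)(=O)c1ccc(C)cc1)c1cccc2OC(C)(C)Oc12 | intermediate
19 | tert-butyl{[(R)-5-{(2R,3R)-2-[(R)-3-(2,2-dimethyl-1,3-benzodioxol-4-yl)butyl]oxetan-3-yl}-2-methylpentyl]oxy}diphenylsilane (cis-oxetane) | C[C@H](CC[C@H]1OC[C@H]1CCC[C@@H](C)CO[Si](c1ccccc1)(c1ccccc1)C(C)(C)C)c1cccc2OC(C)(C)Oc12 | intermediate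
20 | (2S,6R)-7-[(tert-butyldiphenylsilyl)oxy]-2-[(1S,4R)-5,6-(isopropylidenedioxy)-4-methyl-1,2,3,4-tetrahydronaphthalen-1-yl]-6-methylheptan-1-ol | CC(C)(C)[Si](c1ccccc1)(c1ccccc1)OC[C@H](C)CCC[C@H](CO)[C@@H]1CC[C@@H](C)c2c1ccc1OC(C)(C)Oc12 | intermediate
21 | dilithio derivative of 20 (lithium alkoxide at the C20 oxygen, aryllithium at C7) | CC(C)(C)[Si](c1ccccc1)(c1ccccc1)OC[C@H](C)CCC[C@H](CO[Li])[C@@H]1CC[C@@H](C)c2c1cc([Li])c1OC(C)(C)Oc12 | intermediate
22 | (5R,8S)-8-{(2S,6R)-7-[(tert-butyldiphenylsilyl)oxy]-1-hydroxy-6-methylheptan-2-yl}-3,4-(isopropylidenedioxy)-5-methyl-5,6,7,8-tetrahydronaphthalene-2-carboxylic acid | CC(C)(C)[Si](c1ccccc1)(c1ccccc1)OC[C@H](C)CCC[C@H](CO)[C@@H]1CC[C@@H](C)c2c1cc(C(=O)O)c1OC(C)(C)Oc12 | intermediate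
23 | (5R,8S)-8-[(2S,6R)-1,7-dihydroxy-6-methylheptan-2-yl]-3,4-(isopropylidenedioxy)-5-methyl-5,6,7,8-tetrahydronaphthalene-2-carboxylic acid | OC[C@H](C)CCC[C@H](CO)[C@@H]1CC[C@@H](C)c2c1cc(C(=O)O)c1OC(C)(C)Oc12 | intermediate
24 | (5R,8S)-8-[(2S,6R)-1,7-diacetoxy-6-methylheptan-2-yl]-3,4-(isopropylidenedioxy)-5-methyl-5,6,7,8-tetrahydronaphthalene-2-carboxylic acid | CC(=O)OC[C@H](C)CCC[C@H](COC(C)=O)[C@@H]1CC[C@@H](C)c2c1cc(C(=O)O)c1OC(C)(C)Oc12 | intermediate
25 | (5R,8S)-8-[(2S,6R)-1,7-diacetoxy-6-methylheptan-2-yl]-3,4-dihydroxy-5-methyl-5,6,7,8-tetrahydronaphthalene-2-carboxylic acid (CNP0245723.1) | CC(=O)OC[C@H](C)CCC[C@H](COC(C)=O)[C@@H]1CC[C@@H](C)c2c1cc(C(=O)O)c(O)c2O | target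

**Step count and risks**

Total step count: 13. Longest linear sequence: 11 steps (steps 3–13, from 6).

Steps most likely to fail:

1. Step 10 (ring closure). What may go wrong: ionisation of the Lewis-acid-bound oxetane ahead of arene attack, with hydride shift, loss of stereochemical fidelity at C1 or oligomerisation, and Lewis-acid cleavage of the acetonide. Fallback, setting out from 16 and returning at 20: C1 is activated as a β-lactone, whose acyl-bound oxygen is a better leaving group, instead of as an ether. Hydrolysis of the auxiliary in 16 with LiOH/H2O2 (THF/H2O, 0 °C) should give the β-hydroxy acid (2S,3R,6R)-2-{(R)-5-[(tert-butyldiphenylsilyl)oxy]-4-methylpentyl}-6-(2,2-dimethyl-1,3-benzodioxol-4-yl)-3-hydroxyheptanoic acid F1. Carboxyl activation with PhSO2Cl in pyridine (0 °C) should close the cis-β-lactone (3S,4R)-3-{(R)-5-[(tert-butyldiphenylsilyl)oxy]-4-methylpentyl}-4-[(R)-3-(2,2-dimethyl-1,3-benzodioxol-4-yl)butyl]oxetan-2-one F2 with retention at C1. A Lewis acid such as Sc(OTf)3 (CH2Cl2, −40 °C to rt) should then effect Friedel–Crafts alkyl–oxygen cleavage by C8a with inversion to give the tetralin acid (2S,6R)-7-[(tert-butyldiphenylsilyl)oxy]-2-[(1S,4R)-5,6-(isopropylidenedioxy)-4-methyl-1,2,3,4-tetrahydronaphthalen-1-yl]-6-methylheptanoic acid F3, and LiAlH4 (THF, 0 °C) reduces the acid to 20.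

2. Step 2. What may go wrong: arylation at the alkene carbon nearer the hydroxyl, weak face discrimination with the ortho-oxygenated aryl group, or protodeboronation and homocoupling of the electron-rich boronic acid. Fallback, setting out from 3 and returning at 5: Hayashi–Miyaura conjugate addition of 3 to ethyl (E)-crotonate (Rh(acac)(C2H4)2, the BINAP antipode that gives the R product, dioxane/H2O, 100 °C) should give ethyl (R)-3-(2,2-dimethyl-1,3-benzodioxol-4-yl)butanoate F4. Reduction with i-Bu2AlH (toluene, −78 °C) should give (R)-3-(2,2-dimethyl-1,3-benzodioxol-4-yl)butanal F5. Wittig reaction with Ph3P=CHOMe (from (methoxymethyl)triphenylphosphonium chloride and KN(SiMe3)2, THF, 0 °C) should give the enol ether 4-[(R)-5-methoxypent-4-en-2-yl]-2,2-dimethyl-1,3-benzodioxole F6 as an E/Z mixture, and brief hydrolysis (dilute aq. HCl, THF, 0 °C) gives 5.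

3. Step 13. What may go wrong: slow hydrolysis of the ketal on the electron-poor, carboxyl-bearing ring, so that the longer acid exposure begins to cleave the primary acetates. Fallback, setting out from 23 and returning at 25: unmasking and acetylation are reversed. Step 12 is stopped after the fluoride stage and 23 is isolated. Aqueous HCl in THF at 50 °C, with no ester yet present, should remove the acetonide to give (5R,8S)-8-[(2S,6R)-1,7-dihydroxy-6-methylheptan-2-yl]-3,4-dihydroxy-5-methyl-5,6,7,8-tetrahydronaphthalene-2-carboxylic acid F7. Ac2O/pyridine/DMAP should acetylate all four hydroxyls to give (5R,8S)-3,4-diacetoxy-8-[(2S,6R)-1,7-diacetoxy-6-methylheptan-2-yl]-5-methyl-5,6,7,8-tetrahydronaphthalene-2-carboxylic acid F8. NH4OAc in aqueous MeOH at rt should then cleave only the two aryl acetates, which are far more labile than the alkyl acetates, to give 25.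

Further compounds
F1 | step 10 | (2S,3R,6R)-2-{(R)-5-[(tert-butyldiphenylsilyl)oxy]-4-methylpentyl}-6-(2,2-dimethyl-1,3-benzodioxol-4-yl)-3-hydroxyheptanoic acid | C[C@H](CC[C@@H](O)[C@H](CCC[C@@H](C)CO[Si](c1ccccc1)(c1ccccc1)C(C)(C)C)C(=O)O)c1cccc2OC(C)(C)Oc12
F2 | step 10 | (3S,4R)-3-{(R)-5-[(tert-butyldiphenylsilyl)oxy]-4-methylpentyl}-4-[(R)-3-(2,2-dimethyl-1,3-benzodioxol-4-yl)butyl]oxetan-2-one | C[C@H](CC[C@H]1OC(=O)[C@H]1CCC[C@@H](C)CO[Si](c1ccccc1)(c1ccccc1)C(C)(C)C)c1cccc2OC(C)(C)Oc12
F3 | step 10 | (2S,6R)-7-[(tert-butyldiphenylsilyl)oxy]-2-[(1S,4R)-5,6-(isopropylidenedioxy)-4-methyl-1,2,3,4-tetrahydronaphthalen-1-yl]-6-methylheptanoic acid | CC(C)(C)[Si](c1ccccc1)(c1ccccc1)OC[C@H](C)CCC[C@H](C(=O)O)[C@@H]1CC[C@@H](C)c2c1ccc1OC(C)(C)Oc12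
F4 | step 2 | ethyl (R)-3-(2,2-dimethyl-1,3-benzodioxol-4-yl)butanoate | CCOC(=O)C[C@@H](C)c1cccc2OC(C)(C)Oc12
F5 | step 2 | (R)-3-(2,2-dimethyl-1,3-benzodioxol-4-yl)butanal | O=CC[C@@H](C)c1cccc2OC(C)(C)Oc12
F6 | step 2 | 4-[(R)-5-methoxypent-4-en-2-yl]-2,2-dimethyl-1,3-benzodioxole (E/Z mixture) | COC=CC[C@@H](C)c1cccc2OC(C)(C)Oc12
F7 | step 13 | (5R,8S)-8-[(2S,6R)-1,7-dihydroxy-6-methylheptan-2-yl]-3,4-dihydroxy-5-methyl-5,6,7,8-tetrahydronaphthalene-2-carboxylic acid | OC[C@H](C)CCC[C@H](CO)[C@@H]1CC[C@@H](C)c2c1cc(C(=O)O)c(O)c2O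
F8 | step 13 | (5R,8S)-3,4-diacetoxy-8-[(2S,6R)-1,7-diacetoxy-6-methylheptan-2-yl]-5-methyl-5,6,7,8-tetrahydronaphthalene-2-carboxylic acid | CC(=O)OC[C@H](C)CCC[C@H](COC(C)=O)[C@@H]1CC[C@@H](C)c2c1cc(C(=O)O)c(OC(C)=O)c2OC(C)=O
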